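**Retrosynthetic overview**
1. Target 8 ⇐ 7,7''-di-O-benzyl ether 7 (hydrogenolysis as the last step).
2. 7 ⇐ two identical (2S)-flavanone enoxysilanes 6, joined at C3–C3'' by oxidative homocoupling; both C3 centres are set trans to the C2 aryl groups by substrate control.
3. 6 ⇐ (2S)-flavanone 5 ⇐ chromone 3 + arylboronic acid 4 by Rh-catalysed asymmetric 1,4-addition; this is the only catalyst-controlled stereocentre.
4. 3 ⇐ 5,7-dihydroxychromone 1 by one-pot 7-O-benzylation / 5-O-methylation.
5. Ring order: both benzopyranone rings are bought in 1 and the B-rings are appended in step 2; no ring is formed, and the last skeletal bond made is C3–C3''.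

Assumption: 1, 4 and the chiral ligand are taken as catalogue items, and flavonoid numbering (C2/C3/C4, doubly primed for the second half) is used, the target being (2S,3R,2''S,3''R).

**Step 1**
Reactants: 1 5,7-dihydroxy-4H-chromen-4-one
Product: 3 7-(benzyloxy)-5-methoxy-4H-chromen-4-one, via 7-(benzyloxy)-5-hydroxy-4H-chromen-4-one 2 (not isolated)
Conditions: BnBr (1.05 eq), K2CO3 (1.2 eq), DMF, rt; then MeI (5 eq), K2CO3 (3 eq), 50 °C
Reagents that add atoms: benzyl bromide BrCc1ccccc1; methyl iodide CI
Why: Sequential Williamson etherification, in which the acidic 7-OH is alkylated first at rt while the 5-OH, hydrogen-bonded to C4=O, is methylated only in the forcing second stage.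

**Step 2**
Reactants: 3 7-(benzyloxy)-5-methoxy-4H-chromen-4-one; 4 (4-methoxyphenyl)boronic acid (3 eq)
Product: 5 (2S)-7-(benzyloxy)-5-methoxy-2-(4-methoxyphenyl)chroman-4-one
Conditions: [Rh(OH)((S)-MeO-F12-BIPHEP)]2 (1.5 mol %), CH2Cl2/H2O 10:1, 20 °C [ligand = (S)-6,6'-dimethoxybiphenyl-2,2'-diylbis[bis(3,4,5-trifluorophenyl)phosphine]]
Reagents that add atoms: none
Why: Hayashi–Miyaura Rh-catalysed asymmetric 1,4-addition, in which the aryl–Rh(I) species adds to C2=C3 on the face selected by the (S)-biaryl bisphosphine (the same sense that gives (S)-3-arylcyclohexanones from cyclohexenone) and water protonates the Rh enolate, setting C2 as S.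

**Step 3**
Reactants: 5 (2S)-7-(benzyloxy)-5-methoxy-2-(4-methoxyphenyl)chroman-4-one
Product: 6 (2S)-7-(benzyloxy)-5-methoxy-2-(4-methoxyphenyl)-4-[(trimethylsilyl)oxy]-2H-chromene
Conditions: TMSOTf (1.3 eq), Et3N (2 eq), CH2Cl2, 0 °C; pentane, filter, concentrate, use crude
Reagents that add atoms: trimethylsilyl triflate C[Si](C)(C)OS(=O)(=O)C(F)(F)F
Why: Soft enolisation (silyl triflate/amine) gives the enoxysilane without a free enolate, which could open the pyranone by E1cB (retro-oxa-Michael) and racemise C2, so C2 stays S.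

**Step 4**
Reactants: 6 (2S)-7-(benzyloxy)-5-methoxy-2-(4-methoxyphenyl)-4-[(trimethylsilyl)oxy]-2H-chromene (two molecules)
Product: 7 (2S,3R,2''S,3''R)-7,7''-bis(benzyloxy)-5,5''-dimethoxy-2,2''-bis(4-methoxyphenyl)-3,3''-bichromane-4,4''-dione
Conditions: CAN (2.2 eq per dimer), NaHCO3 (4.5 eq), MeCN, −30 → 0 °C
Reagents that add atoms: none
Why: Oxidative enoxysilane homocoupling (Ce(IV) single-electron oxidation, the radical cation/α-keto radical adds to C3 of a second enoxysilane, then second oxidation and desilylation) forms each new C3 centre anti to its C2 aryl group, and since both halves are 2S the trans,trans product can only be the C2-symmetric (2S,3R,2''S,3''R) isomer, which is also the thermodynamic arrangement at the epimerisable C3 centres.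

**Step 5**
Reactants: 7 (2S,3R,2''S,3''R)-7,7''-bis(benzyloxy)-5,5''-dimethoxy-2,2''-bis(4-methoxyphenyl)-3,3''-bichromane-4,4''-dione
Product: 8 4',4''',5,5''-tetramethylchamaejasmin
Conditions: H2 (1 atm), 10% Pd/C, EtOAc/THF, rt, stop at full debenzylation
Reagents that add atoms: none
Why: Catalytic hydrogenolysis cleaves the two aryl benzyl ethers much faster than the C2–O bond or the deactivated C4 ketone react, and the neutral conditions leave all four stereocentres untouched.

**Compound list**
1 | 5,7-dihydroxy-4H-chromen-4-one | O=c1ccoc2cc(O)cc(O)c12 | starting material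
2 | 7-(benzyloxy)-5-hydroxy-4H-chromen-4-one | O=c1ccoc2cc(OCc3ccccc3)cc(O)c12 | intermediate (not isolated)
3 | 7-(benzyloxy)-5-methoxy-4H-chromen-4-one | COc1cc(OCc2ccccc2)cc2occc(=O)c12 | intermediate
4 | (4-methoxyphenyl)boronic acid | COc1ccc(B(O)O)cc1 | starting material
5 | (2S)-7-(benzyloxy)-5-methoxy-2-(4-methoxyphenyl)chroman-4-one | COc1ccc([C@H]2Oc3cc(OCc4ccccc4)cc(OC)c3C(=O)C2)cc1 | intermediate
6 | (2S)-7-(benzyloxy)-5-methoxy-2-(4-methoxyphenyl)-4-[(trimethylsilyl)oxy]-2H-chromene | COc1ccc([C@H]2Oc3cc(OCc4ccccc4)cc(OC)c3C(O[Si](C)(C)C)=C2)cc1 | intermediate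
7 | (2S,3R,2''S,3''R)-7,7''-bis(benzyloxy)-5,5''-dimethoxy-2,2''-bis(4-methoxyphenyl)-3,3''-bichromane-4,4''-dione | COc1ccc([C@H]2Oc3cc(OCc4ccccc4)cc(OC)c3C(=O)[C@@H]2[C@H]2C(=O)c3c(OC)cc(OCc4ccccc4)cc3O[C@@H]2c2ccc(OC)cc2)cc1 | intermediate
8 | 4',4''',5,5''-tetramethylchamaejasmin, (2S,3R,2''S,3''R)-7,7''-dihydroxy-5,5''-dimethoxy-2,2''-bis(4-methoxyphenyl)-3,3''-bichromane-4,4''-dione | COc1ccc([C@H]2Oc3cc(O)cc(OC)c3C(=O)[C@@H]2[C@H]2C(=O)c3c(OC)cc(O)cc3O[C@@H]2c2ccc(OC)cc2)cc1 | target

**Totals**
Total step count: 5. Longest linear sequence: 5 (fully linear from 1; step 4 joins two molecules of the same intermediate).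

**Three steps most likely to fail**

Step 4 (oxidative dimerisation) is the riskiest. The hindered secondary radical may be over-oxidised to the flavone instead of coupling, and 2,3-cis epimers may form. The fallback sets out from 5 and returns at 7. Two molecules of 5 are tied together with i-Pr2Si(OTf)2 (0.5 eq) and Et3N in CH2Cl2 to give the silicon-tethered bis-enol ether diisopropylbis{[(2S)-7-(benzyloxy)-5-methoxy-2-(4-methoxyphenyl)-2H-chromen-4-yl]oxy}silane F1. CAN/NaHCO3 in MeCN/EtCN at −20 °C then forms the C3–C3'' bond intramolecularly through a seven-membered transition state. This outruns over-oxidation and favours the C2-symmetric (3R,3''R) diastereomer; loss of the silicon on work-up gives 7.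

Step 2 (asymmetric 1,4-addition) may be sluggish or give insufficient ee on the electron-rich 5,7-dialkoxychromone, or suffer 1,2-over-addition. The sense of induction is predicted by analogy and must be confirmed by chiral HPLC. The fallback sets out from 3 and returns at 5. Copper-catalysed 1,4-addition of 4-methoxyphenylmagnesium bromide (CuBr·SMe2 10 mol %, THF, −40 °C, NH4Cl quench) gives racemic 7-(benzyloxy)-5-methoxy-2-(4-methoxyphenyl)chroman-4-one F2. Preparative chiral SFC on a polysaccharide phase then delivers 5, and the unwanted (2R)-7-(benzyloxy)-5-methoxy-2-(4-methoxyphenyl)chroman-4-one F3 is set aside. This replaces asymmetric catalysis by resolution.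

Step 5 (hydrogenolysis) may cleave the doubly activated C2–O bond (a p-methoxybenzylic aryl ether) or reduce C4=O on the precious dimer. The fallback sets out from 7 and returns directly at 8. It is a non-reductive Lewis-acid debenzylation: BCl3 with pentamethylbenzene as cation scavenger in CH2Cl2 at −78 °C, quenched cold with MeOH so that the peri 5-OMe groups are not demethylated. It needs no H2 and no metal, and makes no new intermediate.

**Further compounds**
F1 | step 4 | diisopropylbis{[(2S)-7-(benzyloxy)-5-methoxy-2-(4-methoxyphenyl)-2H-chromen-4-yl]oxy}silane | COc1ccc([C@H]2Oc3cc(OCc4ccccc4)cc(OC)c3C(O[Si](C(C)C)(C(C)C)OC3=C[C@@H](c4ccc(OC)cc4)Oc4cc(OCc5ccccc5)cc(OC)c34)=C2)cc1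
F2 | step 2 | racemic 7-(benzyloxy)-5-methoxy-2-(4-methoxyphenyl)chroman-4-one | COc1ccc(C2Oc3cc(OCc4ccccc4)cc(OC)c3C(=O)C2)cc1
F3 | step 2 | (2R)-7-(benzyloxy)-5-methoxy-2-(4-methoxyphenyl)chroman-4-one | COc1ccc([C@@H]2Oc3cc(OCc4ccccc4)cc(OC)c3C(=O)C2)cc1
F0 | step 5 | none | none
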